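**Retrosynthetic overview**
1. Target ⇒ cis-7,8-diol of the bicyclic dienone + orsellinic acid: a Mitsunobu esterification inverts C-8 and gives the trans 7-OH/8-acyloxy pattern.
2. cis-Diol ⇒ its pivalaldehyde acetal ⇒ dihydropyranone methyl ketone: an intramolecular aldol condensation closes the carbocycle (C4a=C5), the last ring formed.
3. Dihydropyranone ⇒ hydroxymethylated cyclobutane lactone + pentenynyl lithium: acetylide addition, retro-aldol opening of the cyclobutane and oxa-Michael closure form the pyranone ring first.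
4. Cyclobutane (+ CH2O) ⇒ dioxinone + chiral dioxole: a [2+2] photocycloaddition (de Mayo logic) makes the C6–C7 and C8–C8a bonds.
5. Dioxole ⇒ (S)-lactic acid + pivalaldehyde: the lactate centre is stored in the tert-butyl acetal, which then sets C-7 and C-8; C-8a follows by equilibration.

Assumption: ring atoms are numbered as in isochromene (O2, C1, C3, C4, C4a, C5–C8, C8a); (S)-lactic acid, pivalaldehyde, the diketene–acetone adduct, crotonaldehyde and orsellinic acid are taken as commercial.

**Route**

Step 1
Reactants: 1 (S)-lactic acid; 2 pivalaldehyde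
Product: 3 (2S,5S)-2-tert-butyl-5-methyl-1,3-dioxolan-4-one
Conditions: TsOH·H2O (cat.), H2SO4 (cat.), pentane, reflux, Dean–Stark; recrystallise (pentane, −78 °C)
Reagents that add atoms: none
Why: Acid-catalysed acetalisation of the α-hydroxy acid with azeotropic water removal (Seebach acetalisation) gives the crystalline cis-dioxolanone, the new acetal centre (2S) being set by the lactate centre.

Step 2
Reactants: 3 cis-dioxolanone
Product: 5 (2S,5S)-2-tert-butyl-5-methyl-1,3-dioxolan-4-yl acetate (both C-4 anomers), via lactol aluminate 4 (not isolated)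
Conditions: i-Bu2AlH (1.1 equiv), CH2Cl2, −78 °C; then pyridine, DMAP, Ac2O, −78 °C → rt
Reagents that add atoms: acetic anhydride, CC(=O)OC(C)=O; diisobutylaluminium hydride, CC(C)C[AlH]CC(C)C (its aluminium stays only in intermediate 4)
Why: Low-temperature hydride reduction of the lactone stops at the aluminium hemiacetal 4, which is acetylated in the same flask (reductive acetylation), leaving both stereocentres untouched.

Step 3
Reactants: 5 anomeric acetate
Product: 6 (2R)-2-tert-butyl-4-methyl-1,3-dioxole
Conditions: Me3SiOTf (1.2 equiv), i-Pr2NEt (2.5 equiv), CH2Cl2, −40 → 0 °C; distil from K2CO3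
Reagents that add atoms: none
Why: Me3SiOTf ionises the anomeric acetate to a ring oxocarbenium ion that loses the C-5 proton to the amine (E1 elimination, as in glycal formation), erasing the lactate centre while the untouched tert-butyl acetal centre now stores the chirality.

Step 4
Reactants: 6 (R)-tert-butyl methyl dioxole; 7 diketene–acetone adduct (trimethyl dioxinone)
Product: 8 head-to-tail cis-anti-cis cyclobutane photoadduct (dioxanone and dioxolane rings on opposite faces of the cyclobutane C6–C7–C8–C8a with tert-butyl cis to the C7 methyl and to H-8)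
Conditions: hν (300 nm, Pyrex), dioxole in threefold excess, MeCN–acetone 9:1, 0 °C, Ar
Reagents that add atoms: none
Why: Proposed new method: a de Mayo-type [2+2] photocycloaddition in which the triplet dioxinone bonds through its α-carbon to the unsubstituted dioxole carbon, giving the doubly tertiary, doubly α-oxygenated 1,4-biradical that closes head-to-tail on the dioxole face anti to tert-butyl, so that the stored acetal chirality sets C-7 (S) and C-8 (the dioxinone-derived centres are erased or equilibrated later, so exo and endo adducts converge); the closest known chemistry is the dioxinone–alkene photocycloaddition with enol ethers and ketene acetals and Seebach-type self-regeneration of stereocentres, but a chiral 1,3-dioxole has not been shown as the alkene partner.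

Step 5
Reactants: 8 cyclobutane photoadduct
Product: 10 hydroxymethyl lactone (photoadduct with CH2OH in place of H at C8a), via lithium enolate 9 (not isolated)
Conditions: LiN(i-Pr)2 (1.1 equiv), THF, −78 °C; CH2O (g), −78 °C; AcOH
Reagents that add atoms: formaldehyde, C=O; lithium diisopropylamide, [Li+].CC(C)[N-]C(C)C (its lithium stays only in intermediate 9)
Why: Ester-enolate aldol reaction of the dioxanone enolate 9 with monomeric formaldehyde, the cis ring fusion forcing CH2OH into the place of the former hydrogen (this centre becomes epimerisable in step 7 anyway).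

Step 6
Reactants: 11 (E)-crotonaldehyde
Product: 12 (E)-1,1-dibromopenta-1,3-diene
Conditions: CBr4, PPh3, CH2Cl2, 0 °C
Reagents that add atoms: carbon tetrabromide, BrC(Br)(Br)Br
Why: Corey–Fuchs dibromo-olefination (Wittig reaction of the dibromomethylene ylide) of the enal, which keeps the E double bond.

Step 7
Reactants: 10 hydroxymethyl lactone; 12 (E)-dibromopentadiene
Product: 16 6-[(E)-prop-1-enyl]-2,3-dihydro-4H-pyran-4-one whose C-3 (C8a) carries the 5-acetyl-2-tert-butyl-5-methyl-1,3-dioxolan-4-yl group (C8a epimers), via lithium acetylide 13 (not isolated), via alkynyl hemiketal 14 (not isolated), via hydroxy ynone 15 (not isolated)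
Conditions: dibromide (2.2 equiv), n-BuLi (4.4 equiv), THF, −78 → 0 °C; add lactone, −78 → −30 °C; AcOH, −78 °C → rt; then TsOH·H2O (10 mol%), CH2Cl2, rt
Reagents that add atoms: n-butyllithium, [Li]CCCC (its lithium stays only in intermediate 13)
Why: n-BuLi turns 12 into acetylide 13 (second stage of the Corey–Fuchs sequence), which adds once to the lactone-type carbonyl of 10 to give hemiketal 14, and loss of acetone, strain-driven retro-aldol opening of the cyclobutanol (the de Mayo fragmentation) and acid-catalysed 6-endo-dig oxa-Michael closure of β-hydroxy ynone 15 give the dihydropyranone with C-7 and C-8 untouched.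

Step 8
Reactants: 16 dihydropyranone methyl ketone
Product: 17 bicyclic dienone as its 7,8-O-pivalaldehyde acetal (tert-butyl cis to the C7 methyl and to H-8)
Conditions: TsOH (anhydrous, 0.3 equiv), toluene, 4 Å MS, 70 °C
Reagents that add atoms: none
Why: Acid-catalysed intramolecular aldol condensation (Robinson-type closure of the 1,5-diketone, the methyl ketone enol attacking the O-protonated vinylogous-ester carbonyl, then dehydration to the push–pull dienone), with C-8a equilibrating through the pyranone enol to the isomer having C1 trans to the C-8 oxygen (8aS).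

Step 9
Reactants: 17 acetal-protected bicyclic dienone
Product: 18 (7S,8S,8aS)-7,8-dihydroxy-7-methyl-3-[(E)-prop-1-enyl]-1,7,8,8a-tetrahydro-6H-isochromen-6-one
Conditions: CF3CO2H–H2O 9:1, 0 °C → rt
Reagents that add atoms: none
Why: Aqueous acid hydrolysis of the pivalaldehyde acetal frees the cis-diol without touching a stereocentre, the vinylogous-ester dienol ether being stable to acid as in azaphilones.

Step 10
Reactants: 18 cis-diol; 19 orsellinic acid
Product: 20 (7S,8R,8aS)-7-hydroxy-7-methyl-6-oxo-3-[(E)-prop-1-enyl]-6,7,8,8a-tetrahydro-1H-isochromen-8-yl 2,4-dihydroxy-6-methylbenzoate (target)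
Conditions: PPh3 (2.0 equiv), DIAD (2.0 equiv), toluene–THF, 0 °C → rt
Reagents that add atoms: none
Why: Mitsunobu esterification in which only the secondary C-8 hydroxyl is activated and is displaced in an SN2 step by the carboxylate (the acid is far more acidic than its phenols, so the carboxylate is the nucleophile), inverting C-8 to R while the tertiary C-7 hydroxyl stays free.

**Compound list**
1 | (S)-lactic acid | C[C@H](O)C(=O)O | starting material
2 | pivalaldehyde | CC(C)(C)C=O | starting material
3 | (2S,5S)-2-tert-butyl-5-methyl-1,3-dioxolan-4-one | C[C@@H]1O[C@H](C(C)(C)C)OC1=O | intermediate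
4 | diisobutylaluminium (2S,5S)-2-tert-butyl-5-methyl-1,3-dioxolan-4-olate (not isolated) | C[C@@H]1O[C@H](C(C)(C)C)OC1O[Al](CC(C)C)CC(C)C | intermediate
5 | (2S,5S)-2-tert-butyl-5-methyl-1,3-dioxolan-4-yl acetate (C-4 anomers) | C[C@@H]1O[C@H](C(C)(C)C)OC1OC(C)=O | intermediate
6 | (2R)-2-tert-butyl-4-methyl-1,3-dioxole | CC1=CO[C@@H](C(C)(C)C)O1 | intermediate
7 | 2,2,6-trimethyl-4H-1,3-dioxin-4-one (diketene–acetone adduct) | CC1=CC(=O)OC(C)(C)O1 | starting material
8 | head-to-tail cis-anti-cis cyclobutane photoadduct of 6 and 7 | CC1(C)OC(=O)[C@H]2[C@@H]3O[C@@H](C(C)(C)C)O[C@]3(C)[C@@]2(C)O1 | intermediate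
9 | lithium enolate of 8 (not isolated) | CC1(C)OC([O-])=C2[C@@H]3O[C@@H](C(C)(C)C)O[C@]3(C)[C@@]2(C)O1.[Li+] | intermediate
10 | α-hydroxymethyl lactone (8 with CH2OH at C8a) | CC1(C)OC(=O)[C@@]2(CO)[C@@H]3O[C@@H](C(C)(C)C)O[C@]3(C)[C@@]2(C)O1 | intermediate
11 | (E)-but-2-enal (crotonaldehyde) | C/C=C/C=O | starting material
12 | (E)-1,1-dibromopenta-1,3-diene | C/C=C/C=C(Br)Br | intermediate
13 | lithium (E)-pent-3-en-1-yn-1-ide (not isolated) | C/C=C/C#[C-].[Li+] | intermediate
14 | alkynyl hemiketal from 13 and 10 (not isolated; hemiketal carbon undefined) | CC1(C)OC(O)(C#C/C=C/C)[C@@]2(CO)[C@@H]3O[C@@H](C(C)(C)C)O[C@]3(C)[C@@]2(C)O1 | intermediate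
15 | β-hydroxy ynone methyl ketone (not isolated; C8a epimers) | C/C=C/C#CC(=O)C(CO)[C@@H]1O[C@@H](C(C)(C)C)O[C@]1(C)C(C)=O | intermediate
16 | dihydropyranone methyl ketone (C8a epimers) | C/C=C/C1=CC(=O)C(CO1)[C@@H]2O[C@@H](C(C)(C)C)O[C@]2(C)C(C)=O | intermediate
17 | pivalaldehyde acetal of 18 | C/C=C/C1=CC2=CC(=O)[C@@]3(C)O[C@H](C(C)(C)C)O[C@H]3[C@@H]2CO1 | intermediate
18 | (7S,8S,8aS)-7,8-dihydroxy-7-methyl-3-[(E)-prop-1-enyl]-1,7,8,8a-tetrahydro-6H-isochromen-6-one | C/C=C/C1=CC2=CC(=O)[C@@](C)(O)[C@@H](O)[C@@H]2CO1 | intermediate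
19 | orsellinic acid (2,4-dihydroxy-6-methylbenzoic acid) | Cc1cc(O)cc(O)c1C(=O)O | starting material
20 | CNP0130178.4, (7S,8R,8aS) orsellinate | C/C=C/C1=CC2=CC(=O)[C@@](C)(O)[C@H](OC(=O)c3c(C)cc(O)cc3O)[C@@H]2CO1 | target

**Step count**
Total step count: 10. Longest linear sequence: 9 (steps 1–5 and 7–10; step 6 is the side branch).

**Three steps most likely to fail**

Step 4 (the proposed new photocycloaddition). The risks are head-to-head regiochemistry, slow reaction at the crowded vicinal quaternary carbons, and dioxinone dimerisation. The fallback uses only established ionic chemistry, sets out from 3 and comes back at 16. Seebach aldol of 3 (LiN(i-Pr)2, THF, −78 °C; acetaldehyde; Et3SiOTf added to the same flask) gives (2S,5R)-2-tert-butyl-5-methyl-5-[1-(triethylsilyloxy)ethyl]-1,3-dioxolan-4-one F1, with the new bond anti to tert-butyl. Reductive acetylation as in step 2 gives the 4-acetoxy acetal F2. Separately, acetylide 13 is added to commercial 3-(tert-butyldimethylsilyloxy)propanal to give propargylic alcohol F3, and MnO2 gives ynone F4. TsOH in MeOH removes the silyl group and closes 6-[(E)-prop-1-enyl]-2,3-dihydro-4H-pyran-4-one F5, and Me3SiOTf/Et3N gives its silyl dienol ether F6. Coupling of F2 with F6 (Me3SiOTf cat., CH2Cl2, −78 °C; Mukaiyama-type attack on the ring oxocarbenium ion on the face anti to tert-butyl, the C-8 epimer being removed by chromatography if it forms) gives the coupled silyl ether F7. HF·pyridine then gives the secondary alcohol F8, and Dess–Martin oxidation gives 16, after which steps 8–10 run unchanged.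

Step 8 (aldol condensation onto the weakly electrophilic pyranone carbonyl; β-elimination of the C-8 acetal oxygen can compete). The fallback changes the ring order, sets out from 10 and comes back at 17. Silylation (t-BuPh2SiCl, imidazole, DMAP, DMF) gives the tert-butyldiphenylsilyl ether F9. Addition of acetylide 13 and fragmentation as in step 7, but with an AcOH quench and Et3N in place of TsOH, gives the silyl-protected ynone methyl ketone F10. Acid-catalysed aldol condensation of the methyl ketone onto the far more electrophilic ynone carbonyl (TsOH, benzene, 50 °C; the silyl ether blocks the oxa-Michael path) gives the 3-alkynyl cyclohexenone F11. Bu4NF frees the C1 alkoxide, which closes the pyran ring by 6-endo-dig 1,6-oxa-Michael addition to give 17.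

Step 10 (SN2 at C-8 next to a quaternary carbon; a stable dioxaphospholane, elimination towards C-8a or phenol alkylation may intervene). The fallback replaces the Mitsunobu activation by a cyclic sulfate, sets out from 18 and comes back at 20. 1,1'-Sulfonyldiimidazole and NaH in DMF at −40 °C give the 7,8-cyclic sulfate F12. Caesium orsellinate F13, made in the flask from 19 and Cs2CO3, opens it at the secondary C-8 with inversion (DMF, 50 °C) to give the C-7 sulfate monoester F14. Catalytic H2SO4 in THF–H2O hydrolyses the sulfate to give 20.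

**Further compounds**
F1 | step 4 | (2S,5R)-2-tert-butyl-5-methyl-5-[1-(triethylsilyloxy)ethyl]-1,3-dioxolan-4-one (carbinol epimers) | CC(O[Si](CC)(CC)CC)[C@@]1(C)O[C@H](C(C)(C)C)OC1=O
F2 | step 4 | (2S,5R)-2-tert-butyl-5-methyl-5-[1-(triethylsilyloxy)ethyl]-1,3-dioxolan-4-yl acetate (C-4 anomers) | CC(O[Si](CC)(CC)CC)[C@@]1(C)O[C@H](C(C)(C)C)OC1OC(C)=O
F3 | step 4 | (E)-1-(tert-butyldimethylsilyloxy)oct-6-en-4-yn-3-ol | C/C=C/C#CC(O)CCO[Si](C)(C)C(C)(C)C
F4 | step 4 | (E)-1-(tert-butyldimethylsilyloxy)oct-6-en-4-yn-3-one | C/C=C/C#CC(=O)CCO[Si](C)(C)C(C)(C)C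
F5 | step 4 | 6-[(E)-prop-1-enyl]-2,3-dihydro-4H-pyran-4-one | C/C=C/C1=CC(=O)CCO1
F6 | step 4 | 6-[(E)-prop-1-enyl]-4-(trimethylsilyloxy)-2H-pyran | C/C=C/C1=CC(O[Si](C)(C)C)=CCO1
F7 | step 4 | triethylsilyl ether of the C-6 carbinol analogue of 16 | C/C=C/C1=CC(=O)C(CO1)[C@@H]2O[C@@H](C(C)(C)C)O[C@]2(C)C(C)O[Si](CC)(CC)CC
F8 | step 4 | C-6 carbinol analogue of 16 | C/C=C/C1=CC(=O)C(CO1)[C@@H]2O[C@@H](C(C)(C)C)O[C@]2(C)C(C)O
F9 | step 8 | tert-butyldiphenylsilyl ether of 10 | CC1(C)OC(=O)[C@@]2(CO[Si](c4ccccc4)(c4ccccc4)C(C)(C)C)[C@@H]3O[C@@H](C(C)(C)C)O[C@]3(C)[C@@]2(C)O1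
F10 | step 8 | tert-butyldiphenylsilyl ether of 15 | C/C=C/C#CC(=O)C(CO[Si](c2ccccc2)(c2ccccc2)C(C)(C)C)[C@@H]1O[C@@H](C(C)(C)C)O[C@]1(C)C(C)=O
F11 | step 8 | 3-[(E)-pent-3-en-1-ynyl]cyclohex-2-enone with the 4-(tert-butyldiphenylsilyloxymethyl) group and the 5,6-pivalaldehyde acetal | C/C=C/C#CC1=CC(=O)[C@@]2(C)O[C@H](C(C)(C)C)O[C@H]2[C@@H]1CO[Si](c3ccccc3)(c3ccccc3)C(C)(C)C
F12 | step 10 | 7,8-cyclic sulfate of 18 | C/C=C/C1=CC2=CC(=O)[C@@]3(C)OS(=O)(=O)O[C@H]3[C@@H]2CO1
F13 | step 10 | caesium 2,4-dihydroxy-6-methylbenzoate | Cc1cc(O)cc(O)c1C(=O)[O-].[Cs+]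
F14 | step 10 | caesium 7-O-sulfate of 20 | C/C=C/C1=CC2=CC(=O)[C@@](C)(OS(=O)(=O)[O-])[C@H](OC(=O)c3c(C)cc(O)cc3O)[C@@H]2CO1.[Cs+]
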